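## Retrosynthetic overview

1. **Feature.** In the 7′-hydroxycoumarin half, benzenoid ring B has C8′–H between the oxygen-bearing C7′ and C8a′. Its other carbons carry C4′ (at C4a′), a methyl group (C5′) and ring A (C6′). This fully substituted orsellinate maps onto a 6-alkoxy-2-pyranone-5-carboxylate plus HC≡C–OR.
2. **Key disconnection.** C6′–C7′ and C8′–C8a′ are made by inverse-demand [4+2] addition of ynol ether 19 to pyranone 14, followed by loss of CO2, so ring B is made from a pyranone ring.
3. **Pyranone 14.** Arylacetate 6, whose CH2 carbon becomes C6′, is joined to methoxyethylidenemalonate 9. The ring is then closed from the acid side by cyclodehydration, never under alkoxide.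
4. **After ring B.** Salicylate 23 and the Bestmann ylide give the lactone ring of half B. Ring A is then acetylated, closed with dimethyl carbonate, O-methylated and debenzylated.
5. **Ring order.** Ring A (bought), then the sacrificial 2-pyranone, then ring B, then the lactone ring of half B, then the lactone ring of half A.

Key step: step 7

Assumption: the SMILES carries no descriptor for the C8–C6′ axis, so the racemic pair of atropisomers is taken as the target.

## Route

Step 1
Reactants: 1 3,5-dimethoxytoluene
Product: 3 2-iodo-1,3-dimethoxy-5-methylbenzene, via aryllithium 2 (not isolated)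
Conditions: n-BuLi (1.1 equiv), THF, 0 °C to rt; I2, THF, −78 °C to rt
Reagents that add atoms: iodine, II
Why: Directed ortho-metalation removes the proton flanked by both methoxy groups (para to the methyl group), and iodinolysis of aryllithium 2 marks the carbon that will hold the inter-ring bond.

Step 2
Reactants: 3 2-iodo-1,3-dimethoxy-5-methylbenzene; 4 tert-butyl bromoacetate
Product: 6 tert-butyl (2,6-dimethoxy-4-methylphenyl)acetate, via Reformatsky reagent 5 (not isolated)
Conditions: 4, Zn dust (Me3SiCl-activated), THF, 40 °C; then 3, Pd(dba)2 (3 mol %), XPhos (6 mol %), THF, 65 °C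
Reagents that add atoms: none
Why: Negishi-type α-arylation with a Reformatsky zinc enolate is non-basic and uses a small CH2 nucleophile, and a bulky biarylphosphine on zerovalent palladium is the usual answer to an electron-rich aryl iodide with two ortho substituents.

Step 3
Reactants: 7 dimethyl malonate; 8 trimethyl orthoacetate
Product: 9 dimethyl 2-(1-methoxyethylidene)propanedioate
Conditions: Ac2O (2.2 equiv), ZnCl2 (5 mol %), 120–135 °C, volatiles distilled off
Reagents that add atoms: none
Why: Orthoester (Claisen-type alkoxyalkylidene) condensation: the dialkoxycarbenium ion from 8 is trapped by the malonate enol, methanol is lost, and acetic anhydride removes the methanol so that the equilibrium moves to the push–pull alkene.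

Step 4
Reactants: 6 tert-butyl (2,6-dimethoxy-4-methylphenyl)acetate; 9 dimethyl 2-(1-methoxyethylidene)propanedioate
Product: 11 1-tert-butyl 5-methyl 2-(2,6-dimethoxy-4-methylphenyl)-4-(methoxycarbonyl)-3-methylpent-3-enedioate (racemic), via lithium enolate 10 (not isolated)
Conditions: LiN(SiMe3)2 (1.05 equiv), THF, −78 °C; 9, −78 to 0 °C; 1 M HCl, 0 °C
Reagents that add atoms: none
Why: Conjugate addition–elimination (vinylogous acyl substitution) of ester enolate 10 at the methoxy-bearing carbon of 9 expels methoxide, which deprotonates the product to a doubly stabilised glutaconate anion and so drives the reaction; the new CH centre is racemic and labile and disappears in step 5.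

Step 5
Reactants: 11 1-tert-butyl 5-methyl 2-(2,6-dimethoxy-4-methylphenyl)-4-(methoxycarbonyl)-3-methylpent-3-enedioate
Product: 14 methyl 3-(2,6-dimethoxy-4-methylphenyl)-6-methoxy-4-methyl-2-oxo-2H-pyran-5-carboxylate, via free acid 12 (not isolated), via mixed anhydride 13 (not isolated)
Conditions: CF3CO2H/CH2Cl2 (1:3), 0 °C to rt; evaporate; (CF3CO)2O (2 equiv), CH2Cl2, 0 °C to rt; evaporate, crystallise with exclusion of moisture
Reagents that add atoms: none
Why: Acidolysis frees only the tert-butyl ester, and mixed anhydride 13 acylates the carbonyl oxygen of the malonate ester that is necessarily cis to it (both substituents on that alkene carbon are esters), after which loss of the C3 proton gives the 2-pyranone; this cyclodehydration is the closure by which carboxyglutaconic esters give 6-alkoxy-2-pyranone carboxylates, and it is run without base because alkoxide would reopen the acyl ketene acetal.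

Step 6
Reactants: 15 1-adamantanol; 16 trichloroethylene
Product: 19 1-(ethynyloxy)adamantane, via dichlorovinyl ether 17 (not isolated), via lithium acetylide 18 (not isolated)
Conditions: KH (1.2 equiv), THF, 0 °C to rt; 16 (1.1 equiv), −50 °C to rt; n-BuLi (2.4 equiv), −78 to −40 °C; H2O, −78 °C to rt
Reagents that add atoms: none
Why: Trichloroethylene route to ynol ethers: the alkoxide gives the (E)-1,2-dichlorovinyl ether 17, and n-BuLi effects dehydrochlorination and chlorine–lithium exchange to acetylide 18, which is protonated; the bridgehead ether is chosen because it has neither the [3,3] shift that destroys benzyl alkynyl ethers on gentle warming nor a retro-ene path (that would need a bridgehead alkene), yet it is still cleaved by acid.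

Step 7
Reactants: 14 methyl 3-(2,6-dimethoxy-4-methylphenyl)-6-methoxy-4-methyl-2-oxo-2H-pyran-5-carboxylate; 19 1-(ethynyloxy)adamantane
Product: 21 methyl 4-(adamantan-1-yloxy)-3-(2,6-dimethoxy-4-methylphenyl)-6-methoxy-2-methylbenzoate, via bicyclic lactone 20 (not isolated)
Conditions: 19 (5 equiv), BHT (5 mol %), toluene (1 M in 14), sealed tube, 135 °C
Reagents that add atoms: none
Why: The lactone carbonyl and the C5 ester make 14 an electron-poor diene, so the electron-rich alkyne 19 adds across C3 and C6 in an asynchronous inverse-electron-demand Diels–Alder reaction in which its unsubstituted carbon bonds first to C6 and the ketenium-like, oxygen-bearing carbon then closes onto C3. The 2-oxabicyclo[2.2.2]octadienone 20 is not expected to survive at this temperature and should extrude CO2 by retro-[4+2], so ring B is closed by an intermolecular [4+2] cycloaddition (a six-membered carbocycle from four pyranone carbons and two alkyne carbons) and aromatised by cycloreversion, which makes the C8′–C8a′ and C6′–C7′ bonds of the target. The closest known reaction type is the benzannulation of 2-pyranone-5-carboxylates with ynamines, alkoxyalkynes and ketene acetals. No stereocentre is carried forward, because the two bridgeheads of racemic 20 become sp2 carbons and the aryl–aryl axis of 21 is not stereogenic while ring A is symmetric. The step needs regioselectivity, and the substrate secures it by polarity: C6 is β to the ester and δ to the lactone carbonyl and is the only electrophilic diene terminus, whereas C3 is the α-carbon of the developing dienolate, so the alkoxy-bearing carbon ends next to the aryl group and C8′ carries hydrogen. The rod-shaped alkyne is the least demanding partner for a terminus shielded by the twisted, di-ortho-substituted aryl group, and the bridgehead ether lets the mixture be held at 135 °C, where a benzyl ynol ether would already have rearranged.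

Step 8
Reactants: 21 methyl 4-(adamantan-1-yloxy)-3-(2,6-dimethoxy-4-methylphenyl)-6-methoxy-2-methylbenzoate
Product: 22 methyl 3-(2,6-dimethoxy-4-methylphenyl)-4,6-dihydroxy-2-methylbenzoate
Conditions: BCl3 (3.5 equiv), CH2Cl2, −78 to 0 °C; H2O
Reagents that add atoms: none
Why: Lewis-acid ether cleavage: the tertiary ether ionises at low temperature and is captured as the chloride, the methoxy group ortho to the ester is cleaved through a six-membered boron chelate, and the two unchelated methoxy groups of ring A should persist at or below 0 °C.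

Step 9
Reactants: 22 methyl 3-(2,6-dimethoxy-4-methylphenyl)-4,6-dihydroxy-2-methylbenzoate
Product: 23 methyl 4-(benzyloxy)-3-(2,6-dimethoxy-4-methylphenyl)-6-hydroxy-2-methylbenzoate
Conditions: BnBr (1.05 equiv), K2CO3 (1.1 equiv), acetone, 50 °C
Reagents that add atoms: benzyl bromide, BrCc1ccccc1
Why: Williamson etherification with one equivalent of halide is selective for the 4-hydroxyl, since the 6-hydroxyl is tied up in a hydrogen bond to the ester carbonyl, the usual selectivity of orsellinates.

Step 10
Reactants: 23 methyl 4-(benzyloxy)-3-(2,6-dimethoxy-4-methylphenyl)-6-hydroxy-2-methylbenzoate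
Product: 25 7-(benzyloxy)-6-(2,6-dimethoxy-4-methylphenyl)-4-methoxy-5-methyl-2H-chromen-2-one, via acyl ylide 24 (not isolated)
Conditions: Ph3P=C=C=O (1.3 equiv), toluene, 110 °C
Reagents that add atoms: (triphenylphosphoranylidene)ketene, O=C=C=P(c1ccccc1)(c1ccccc1)c1ccccc1
Why: Bestmann ylide annulation: the phenol adds to the cumulated ylide to give acyl ylide 24, whose intramolecular Wittig olefination of the neighbouring ester carbonyl closes the lactone ring of half B and keeps the ester methoxy group as the 4′-methoxy enol ether.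

Step 11
Reactants: 25 7-(benzyloxy)-6-(2,6-dimethoxy-4-methylphenyl)-4-methoxy-5-methyl-2H-chromen-2-one
Product: 26 6-(3-acetyl-2,6-dimethoxy-4-methylphenyl)-7-(benzyloxy)-4-methoxy-5-methyl-2H-chromen-2-one (racemic axis)
Conditions: AcOH (1.5 equiv), (CF3CO)2O (2 equiv), 85% H3PO4 (cat.), CH2Cl2, 0 °C to rt
Reagents that add atoms: acetic acid, CC(=O)O
Why: Friedel–Crafts acylation with acetyl trifluoroacetate made in the flask attacks ring A, the most electron-rich ring, at either of its two equivalent free positions (ortho and para to methoxy), while C8′ and C3′ belong to the deactivated coumarin and the metal-halide-free medium leaves the benzyl ether alone; the biaryl axis becomes stereogenic here and 26 is racemic.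

Step 12
Reactants: 26 6-(3-acetyl-2,6-dimethoxy-4-methylphenyl)-7-(benzyloxy)-4-methoxy-5-methyl-2H-chromen-2-one
Product: 27 6-(3-acetyl-2-hydroxy-6-methoxy-4-methylphenyl)-7-(benzyloxy)-4-methoxy-5-methyl-2H-chromen-2-one (racemic axis)
Conditions: BCl3 (2.2 equiv), CH2Cl2, −78 to −20 °C; H2O
Reagents that add atoms: none
Why: Chelation-controlled demethylation: BCl3 bound to the ketone cleaves only the methoxy group ortho to the acetyl group, which is also twisted out of conjugation by the axis, whereas the benzyloxy oxygen is a weakly basic, vinylogous-ester-type oxygen that should survive at low temperature with the reagent limited to one equivalent per carbonyl donor.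

Step 13
Reactants: 27 6-(3-acetyl-2-hydroxy-6-methoxy-4-methylphenyl)-7-(benzyloxy)-4-methoxy-5-methyl-2H-chromen-2-one
Product: 29 8-[7-(benzyloxy)-4-methoxy-5-methyl-2-oxo-2H-chromen-6-yl]-4-hydroxy-7-methoxy-5-methyl-2H-chromen-2-one (racemic axis), via β-keto ester 28 (not isolated)
Conditions: NaH (4 equiv), (MeO)2CO (10 equiv), toluene, 95 °C; 1 M HCl
Reagents that add atoms: dimethyl carbonate, COC(=O)OC
Why: Claisen-type C-methoxycarbonylation of the methyl ketone enolate gives β-keto ester 28, which lactonises onto the phenoxide (the standard 4-hydroxycoumarin synthesis); the dimethyl ester is used so that any alkoxide exchange at the 4′-methoxy group is degenerate, and any opening of lactone B is reversed on acidification.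

Step 14
Reactants: 29 8-[7-(benzyloxy)-4-methoxy-5-methyl-2-oxo-2H-chromen-6-yl]-4-hydroxy-7-methoxy-5-methyl-2H-chromen-2-one
Product: 30 8-[7-(benzyloxy)-4-methoxy-5-methyl-2-oxo-2H-chromen-6-yl]-4,7-dimethoxy-5-methyl-2H-chromen-2-one (racemic axis)
Conditions: Me2SO4 (1.5 equiv), K2CO3 (2 equiv), acetone, reflux
Reagents that add atoms: dimethyl sulfate, COS(=O)(=O)OC
Why: O-Alkylation of the vinylogous acid with a hard methylating agent and carbonate base gives the 4-methoxycoumarin, and no other acidic site is left in 29.

Step 15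
Reactants: 30 8-[7-(benzyloxy)-4-methoxy-5-methyl-2-oxo-2H-chromen-6-yl]-4,7-dimethoxy-5-methyl-2H-chromen-2-one
Product: 31 8-(7-hydroxy-4-methoxy-5-methyl-2-oxo-2H-chromen-6-yl)-4,7-dimethoxy-5-methyl-2H-chromen-2-one (CNP0113839.0, racemic axis)
Conditions: H2 (1 atm), 10% Pd/C, EtOAc/MeOH, rt
Reagents that add atoms: none
Why: Catalytic hydrogenolysis cleaves the benzylic C–O bond under neutral conditions that leave the enol-ether double bonds of both coumarins and all methyl ethers untouched.

## Compound list

1 | 3,5-dimethoxytoluene | Cc1cc(OC)cc(OC)c1 | starting material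
2 | (2,6-dimethoxy-4-methylphenyl)lithium | [Li]c1c(OC)cc(C)cc1OC | intermediate
3 | 2-iodo-1,3-dimethoxy-5-methylbenzene | COc1cc(C)cc(OC)c1I | intermediate
4 | tert-butyl bromoacetate | CC(C)(C)OC(=O)CBr | starting material
5 | bromo(2-tert-butoxy-2-oxoethyl)zinc | CC(C)(C)OC(=O)C[Zn]Br | intermediate
6 | tert-butyl (2,6-dimethoxy-4-methylphenyl)acetate | COc1cc(C)cc(OC)c1CC(=O)OC(C)(C)C | intermediate
7 | dimethyl malonate | COC(=O)CC(=O)OC | starting material
8 | trimethyl orthoacetate | COC(C)(OC)OC | starting material
9 | dimethyl 2-(1-methoxyethylidene)propanedioate | COC(C)=C(C(=O)OC)C(=O)OC | intermediate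
10 | lithium enolate of 6 | [Li]OC(OC(C)(C)C)=Cc1c(OC)cc(C)cc1OC | intermediate
11 | 1-tert-butyl 5-methyl 2-(2,6-dimethoxy-4-methylphenyl)-4-(methoxycarbonyl)-3-methylpent-3-enedioate (racemic) | COC(=O)C(C(=O)OC)=C(C)C(C(=O)OC(C)(C)C)c1c(OC)cc(C)cc1OC | intermediate
12 | 2-(2,6-dimethoxy-4-methylphenyl)-5-methoxy-4-(methoxycarbonyl)-3-methyl-5-oxopent-3-enoic acid (racemic) | COC(=O)C(C(=O)OC)=C(C)C(C(=O)O)c1c(OC)cc(C)cc1OC | intermediate
13 | mixed anhydride of 12 and trifluoroacetic acid (racemic) | COC(=O)C(C(=O)OC)=C(C)C(C(=O)OC(=O)C(F)(F)F)c1c(OC)cc(C)cc1OC | intermediate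
14 | methyl 3-(2,6-dimethoxy-4-methylphenyl)-6-methoxy-4-methyl-2-oxo-2H-pyran-5-carboxylate | COC(=O)c1c(OC)oc(=O)c(-c2c(OC)cc(C)cc2OC)c1C | intermediate
15 | 1-adamantanol | OC12CC3CC(CC(C3)C1)C2 | starting material
16 | trichloroethylene | ClC=C(Cl)Cl | starting material
17 | 1-{[(E)-1,2-dichloroethenyl]oxy}adamantane | Cl/C=C(/Cl)OC12CC3CC(CC(C3)C1)C2 | intermediate
18 | [(adamantan-1-yloxy)ethynyl]lithium | [Li]C#COC12CC3CC(CC(C3)C1)C2 | intermediate
19 | 1-(ethynyloxy)adamantane | C#COC12CC3CC(CC(C3)C1)C2 | intermediate
20 | methyl 8-(adamantan-1-yloxy)-4-(2,6-dimethoxy-4-methylphenyl)-1-methoxy-5-methyl-3-oxo-2-oxabicyclo[2.2.2]octa-5,7-diene-6-carboxylate (racemic) | COC(=O)C1=C(C)C2(C(=O)OC1(OC)C=C2OC34CC5CC(CC(C5)C3)C4)c1c(OC)cc(C)cc1OC | intermediate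
21 | methyl 4-(adamantan-1-yloxy)-3-(2,6-dimethoxy-4-methylphenyl)-6-methoxy-2-methylbenzoate | COC(=O)c1c(OC)cc(OC23CC4CC(CC(C4)C2)C3)c(-c2c(OC)cc(C)cc2OC)c1C | intermediate
22 | methyl 3-(2,6-dimethoxy-4-methylphenyl)-4,6-dihydroxy-2-methylbenzoate | COC(=O)c1c(O)cc(O)c(-c2c(OC)cc(C)cc2OC)c1C | intermediate
23 | methyl 4-(benzyloxy)-3-(2,6-dimethoxy-4-methylphenyl)-6-hydroxy-2-methylbenzoate | COC(=O)c1c(O)cc(OCc2ccccc2)c(-c2c(OC)cc(C)cc2OC)c1C | intermediate
24 | methyl 4-(benzyloxy)-3-(2,6-dimethoxy-4-methylphenyl)-2-methyl-6-{[(triphenylphosphoranylidene)acetyl]oxy}benzoate | COC(=O)c1c(OC(=O)C=P(c2ccccc2)(c2ccccc2)c2ccccc2)cc(OCc2ccccc2)c(-c2c(OC)cc(C)cc2OC)c1C | intermediate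
25 | 7-(benzyloxy)-6-(2,6-dimethoxy-4-methylphenyl)-4-methoxy-5-methyl-2H-chromen-2-one | COc1cc(=O)oc2cc(OCc3ccccc3)c(-c3c(OC)cc(C)cc3OC)c(C)c12 | intermediate
26 | 6-(3-acetyl-2,6-dimethoxy-4-methylphenyl)-7-(benzyloxy)-4-methoxy-5-methyl-2H-chromen-2-one (racemic axis) | COc1cc(=O)oc2cc(OCc3ccccc3)c(-c3c(OC)cc(C)c(C(C)=O)c3OC)c(C)c12 | intermediate
27 | 6-(3-acetyl-2-hydroxy-6-methoxy-4-methylphenyl)-7-(benzyloxy)-4-methoxy-5-methyl-2H-chromen-2-one (racemic axis) | COc1cc(=O)oc2cc(OCc3ccccc3)c(-c3c(OC)cc(C)c(C(C)=O)c3O)c(C)c12 | intermediate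
28 | methyl 3-{3-[7-(benzyloxy)-4-methoxy-5-methyl-2-oxo-2H-chromen-6-yl]-2-hydroxy-4-methoxy-6-methylphenyl}-3-oxopropanoate (racemic axis) | COc1cc(=O)oc2cc(OCc3ccccc3)c(-c3c(OC)cc(C)c(C(=O)CC(=O)OC)c3O)c(C)c12 | intermediate
29 | 8-[7-(benzyloxy)-4-methoxy-5-methyl-2-oxo-2H-chromen-6-yl]-4-hydroxy-7-methoxy-5-methyl-2H-chromen-2-one (racemic axis) | COc1cc(C)c2c(O)cc(=O)oc2c1-c1c(OCc3ccccc3)cc2oc(=O)cc(OC)c2c1C | intermediate
30 | 8-[7-(benzyloxy)-4-methoxy-5-methyl-2-oxo-2H-chromen-6-yl]-4,7-dimethoxy-5-methyl-2H-chromen-2-one (racemic axis) | COc1cc(C)c2c(OC)cc(=O)oc2c1-c1c(OCc3ccccc3)cc2oc(=O)cc(OC)c2c1C | intermediate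
31 | 8-(7-hydroxy-4-methoxy-5-methyl-2-oxo-2H-chromen-6-yl)-4,7-dimethoxy-5-methyl-2H-chromen-2-one, CNP0113839.0 (racemic axis) | COc1cc(C)c2c(OC)cc(=O)oc2c1-c1c(O)cc2oc(=O)cc(OC)c2c1C | target

## Step count and risks

Total steps: 15. Longest linear sequence: 13 (steps 1, 2, 4, 5, 7 to 15). Steps 3 and 6 are side branches.

**Steps most likely to fail**

**1. Step 7.**
- *Risk.* The cycloaddition may be too slow. The 6-methoxy donor raises the diene LUMO and the twisted aryl group shields C3. Oligomerisation of the ynol ether and thermal ring-opening of the pyranone could then consume both partners before bonds form. Erosion of regiocontrol by repulsion between the alkoxy and aryl groups is the second concern.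
- *Fallback.* The inter-ring bond is made by cross-coupling onto a ready-made ring B. The fallback sets out from 2 and returns at 22. Commercial methyl 2,4-dihydroxy-6-methylbenzoate F1 is bis-benzylated (BnBr, K2CO3, DMF) to methyl 2,4-bis(benzyloxy)-6-methylbenzoate F2. NBS in MeCN then brominates the position para to the 2-benzyloxy group to give methyl 4,6-bis(benzyloxy)-3-bromo-2-methylbenzoate F3. Aryllithium 2 is transmetalated with ZnCl2 to (2,6-dimethoxy-4-methylphenyl)zinc chloride F4. A Negishi coupling of F4 with F3 (Pd2(dba)3, RuPhos, THF, 70 °C) gives methyl 4,6-bis(benzyloxy)-3-(2,6-dimethoxy-4-methylphenyl)-2-methylbenzoate F5. Hydrogenolysis (H2, 10% Pd/C) then gives 22.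

**2. Step 4.**
- *Risk.* Proton transfer from the C-methyl group of 9 to the basic, hindered enolate, followed by self-condensation of the acceptor, may outrun carbon–carbon bond formation at the fully substituted β-carbon.
- *Fallback.* A neutral nucleophile is combined with a Lewis-acid-activated acceptor. The fallback sets out from 6 and returns at 11. Compound 6 is converted (LiN(iPr)2, Me3SiCl, THF, −78 °C) into its tert-butyl trimethylsilyl ketene acetal F6. F6 is added to 9 with Sc(OTf)3 (10 mol %) in CH2Cl2. This Mukaiyama–Michael addition, followed by loss of the silyl methyl ether, gives 11 without any strong base in the flask.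

**3. Step 5.**
- *Risk.* After acylation of the ester oxygen, the O-methyl group could be lost instead of the C3 proton. Alternatively, the vinylogous malonic half-acid could decarboxylate before activation. Either process would divert material from the 6-methoxy ring.
- *Fallback.* The ring is closed first as the anhydride and the oxygen is methylated afterwards. The fallback sets out from 12, isolated after the acidolysis, and returns at 14. (COCl)2 with catalytic DMF in CH2Cl2 gives the acid chloride F7. On warming, F7 acylates the neighbouring ester oxygen and chloride removes the methyl group. This gives the glutaconic anhydride, which should rest as its chelated enol, methyl 3-(2,6-dimethoxy-4-methylphenyl)-6-hydroxy-4-methyl-2-oxo-2H-pyran-5-carboxylate F8. CH2N2 in Et2O at 0 °C then methylates the acidic enol oxygen next to the ester to give 14.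

## Further compounds

F1 | step 7 | methyl 2,4-dihydroxy-6-methylbenzoate | COC(=O)c1c(C)cc(O)cc1O
F2 | step 7 | methyl 2,4-bis(benzyloxy)-6-methylbenzoate | COC(=O)c1c(C)cc(OCc2ccccc2)cc1OCc1ccccc1
F3 | step 7 | methyl 4,6-bis(benzyloxy)-3-bromo-2-methylbenzoate | COC(=O)c1c(C)c(Br)c(OCc2ccccc2)cc1OCc1ccccc1
F4 | step 7 | (2,6-dimethoxy-4-methylphenyl)zinc chloride | Cl[Zn]c1c(OC)cc(C)cc1OC
F5 | step 7 | methyl 4,6-bis(benzyloxy)-3-(2,6-dimethoxy-4-methylphenyl)-2-methylbenzoate | COC(=O)c1c(C)c(-c2c(OC)cc(C)cc2OC)c(OCc2ccccc2)cc1OCc1ccccc1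
F6 | step 4 | tert-butyl trimethylsilyl ketene acetal of 6 | C[Si](C)(C)OC(OC(C)(C)C)=Cc1c(OC)cc(C)cc1OC
F7 | step 5 | acid chloride of 12 (racemic) | COC(=O)C(C(=O)OC)=C(C)C(C(=O)Cl)c1c(OC)cc(C)cc1OC
F8 | step 5 | methyl 3-(2,6-dimethoxy-4-methylphenyl)-6-hydroxy-4-methyl-2-oxo-2H-pyran-5-carboxylate | COC(=O)c1c(O)oc(=O)c(-c2c(OC)cc(C)cc2OC)c1C
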